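**Retrosynthetic overview**
1. Target 24 ⇐ late peracid epoxidation of the 1(10)-alkene ⇐ acetonide removal and C8 esterification of macrocyclic alcohol 20.
2. Key step: the C7–C8 bond is formed by SmI2 ketyl-radical 10-exo addition of the C8 aldehyde to C7 of butenolide 19, followed by loss of methoxide. This closes the ten-membered ring, sets C7 and C8, and unveils the α-methylene lactone in one step.
3. Butenolide ⇐ carbonylative lactonization of Z-iodoalkenol 16 ⇐ hydroxyl-directed hydroalumination/iodination of alkyne 14.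
4. 14 ⇐ Nozaki–Hiyama–Kishi coupling (C3–C4) of Z-alkenyl iodide 13 with aldehyde 7; 13 ⇐ asymmetric alkynylation (C6) of Z-iodoenal 10 with methyl propargyl ether; 7 ⇐ carboalumination of a butynol ether and oxirane opening.
5. Ring order: butenolide (five-membered) → ten-membered carbocycle (radical step) → oxirane; a dioxane acetonide is carried in between.

Assumption: positions are labelled with germacrane numbering (C6 lactone carbinol, C7, C8 acyloxy carbon, C1/C10 epoxide with C14 methyl on C10, C3 carbinol, C4=C5 with C15H2OH, C11=C13 methylene, C12 carbonyl); the given SMILES is (1R,3S,4Z,6R,7R,8R,10R) with a (2S)-2-methylbutanoate. The route is a proposal and has not been run.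

**Route**

Step 1
Reactants: 1 but-3-yn-1-ol
Product: 2 (but-3-yn-1-yloxy)triethylsilane
Conditions: TESCl, imidazole, CH2Cl2, 0 °C to rt
Reagents that add atoms: chlorotriethylsilane, CC[Si](Cl)(CC)CC
Why: Standard silylation of a primary alcohol; the primary triethylsilyl ether is chosen because it is later oxidised directly to the aldehyde under Swern conditions.

Step 2
Reactants: 2 (but-3-yn-1-yloxy)triethylsilane; 3 oxirane
Product: 6 (E)-4-methyl-6-(triethylsilyloxy)hex-3-en-1-ol, via alkenyldimethylalane 4 (not isolated), via lithium alkenylalanate 5 (not isolated)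
Conditions: Me3Al, Cp2ZrCl2 (20 mol%), CH2Cl2, 0 °C to rt; n-BuLi, hexane/THF, −78 °C; then 3, −78 to 0 °C
Reagents that add atoms: trimethylaluminium, C[Al](C)C
Why: Negishi zirconium-catalysed carboalumination adds Me and Al syn across the terminal alkyne (Me to the internal carbon), which fixes the E trisubstituted C1=C10 alkene, and the ate complex opens oxirane with retention of alkene geometry.

Step 3
Reactants: 6 (E)-4-methyl-6-(triethylsilyloxy)hex-3-en-1-ol
Product: 7 (E)-4-methyl-6-(triethylsilyloxy)hex-3-enal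
Conditions: Dess–Martin periodinane, NaHCO3, CH2Cl2, 0 °C; used crude
Reagents that add atoms: none
Why: Buffered Dess–Martin oxidation gives the β,γ-unsaturated aldehyde without migration of the alkene into conjugation.

Step 4
Reactants: 8 but-2-yne-1,4-diol
Product: 9 4-hydroxybut-2-ynal
Conditions: activated MnO2, CH2Cl2, rt, stopped at mono-oxidation
Reagents that add atoms: none
Why: MnO2 oxidation of a propargylic alcohol; the electron-poor ynal formed slows oxidation of the second carbinol, so the mono-aldehyde can be isolated.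

Step 5
Reactants: 9 4-hydroxybut-2-ynal
Product: 10 (Z)-4-hydroxy-3-iodobut-2-enal
Conditions: NaI, AcOH, 0 °C to rt
Reagents that add atoms: sodium iodide, [Na+].[I-]
Why: Conjugate hydroiodination of the ynal (iodide adds to the β-carbon, the allenol is protonated anti) gives the Z β-iodoenal with iodine cis to CHO, which fixes the later C4=C5 geometry (C3 cis to C6).

Step 6
Reactants: 10 (Z)-4-hydroxy-3-iodobut-2-enal; 11 3-methoxyprop-1-yne
Product: 13 (2Z,4R)-2-iodo-7-methoxyhept-2-en-5-yne-1,4-diol, via alkynyl(methyl)zinc 12 (not isolated)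
Conditions: 11 (3 equiv), Me2Zn (4 equiv), (S,S)-ProPhenol (20 mol%), Ph3PO (40 mol%), toluene, 0 °C
Reagents that add atoms: none
Why: Trost zinc–ProPhenol asymmetric alkynylation of an enal; ligand-controlled delivery of the alkynyl group to the Si face of the aldehyde sets the C6 carbinol as R, and one extra equivalent of Me2Zn covers the free hydroxyl.

Step 7
Reactants: 13 (2Z,4R)-2-iodo-7-methoxyhept-2-en-5-yne-1,4-diol; 7 (E)-4-methyl-6-(triethylsilyloxy)hex-3-enal
Product: 14 (4R,5Z,7S,9E)-6-(hydroxymethyl)-1-methoxy-10-methyl-12-(triethylsilyloxy)dodeca-5,9-dien-2-yne-4,7-diol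
Conditions: CrCl2 (6 equiv), NiCl2 (2 mol%), (R)-N-[2-(4-isopropyl-4,5-dihydrooxazol-2-yl)-6-methylphenyl]methanesulfonamide, Et3N, THF, rt; C3 epimer removed by chromatography
Reagents that add atoms: none
Why: Nozaki–Hiyama–Kishi coupling (zerovalent nickel inserts into the C–I bond, transmetalation gives the alkenyl trivalent chromium species, which adds to the aldehyde with retention of alkene geometry and tolerates free hydroxyls); the chiral sulfonamide ligand directs Re-face addition to give the 7S (C3) carbinol.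

Step 8
Reactants: 14 (4R,5Z,7S,9E)-6-(hydroxymethyl)-1-methoxy-10-methyl-12-(triethylsilyloxy)dodeca-5,9-dien-2-yne-4,7-diol
Product: 16 (2Z,4R,5Z,7S,9E)-6-(hydroxymethyl)-2-iodo-1-methoxy-10-methyl-12-(triethylsilyloxy)dodeca-2,5,9-triene-4,7-diol, via cyclic sodium alkenylalanate 15 (not isolated)
Conditions: NaAlH2(OCH2CH2OMe)2 (6 equiv), THF, 0 °C; then I2, −78 °C
Reagents that add atoms: iodine, II
Why: Hydroxyl-directed trans-hydroalumination of the propargylic alcohol (hydride to the proximal alkyne carbon C7, aluminium on C11 in a five-membered alanate) and iodination with retention give the Z iodoalkene with iodine cis to the C6 carbinol; low temperature avoids allene formation by loss of methoxide.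

Step 9
Reactants: 16 (2Z,4R,5Z,7S,9E)-6-(hydroxymethyl)-2-iodo-1-methoxy-10-methyl-12-(triethylsilyloxy)dodeca-2,5,9-triene-4,7-diol
Product: 17 (5R)-5-[(1Z,3S,5E)-3-hydroxy-2-(hydroxymethyl)-6-methyl-8-(triethylsilyloxy)octa-1,5-dien-1-yl]-3-(methoxymethyl)furan-2(5H)-one
Conditions: PdCl2(PPh3)2 (5 mol%), CO (1 atm), 2,6-lutidine, THF, rt
Reagents that add atoms: carbon monoxide, [C-]#[O+]
Why: Palladium-catalysed carbonylative lactonization (Stille cyclocarbonylation of a Z-3-iodoallylic alcohol): zerovalent palladium inserts into the C–I bond, CO inserts, and only the cis C6 hydroxyl can close a five-membered ring; the weak base limits γ-epimerisation of the butenolide.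

Step 10
Reactants: 17 (5R)-5-[(1Z,3S,5E)-3-hydroxy-2-(hydroxymethyl)-6-methyl-8-(triethylsilyloxy)octa-1,5-dien-1-yl]-3-(methoxymethyl)furan-2(5H)-one
Product: 18 (5R)-5-{(Z)-[(4S)-2,2-dimethyl-4-[(2E)-3-methyl-5-(triethylsilyloxy)pent-2-en-1-yl]-1,3-dioxan-5-ylidene]methyl}-3-(methoxymethyl)furan-2(5H)-one
Conditions: Me2C(OMe)2, PPTS (cat.), CH2Cl2, rt
Reagents that add atoms: 2,2-dimethoxypropane, COC(C)(C)OC
Why: Acetonide formation (transketalisation) on the only free diol, the O3/O15 1,3-diol, so there is no regiochemical choice at this stage.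

Step 11
Reactants: 18 (5R)-5-{(Z)-[(4S)-2,2-dimethyl-4-[(2E)-3-methyl-5-(triethylsilyloxy)pent-2-en-1-yl]-1,3-dioxan-5-ylidene]methyl}-3-(methoxymethyl)furan-2(5H)-one
Product: 19 (3E)-5-[(4S,5Z)-5-{[(2R)-4-(methoxymethyl)-5-oxo-2,5-dihydrofuran-2-yl]methylidene}-2,2-dimethyl-1,3-dioxan-4-yl]-3-methylpent-3-enal
Conditions: (COCl)2, DMSO, CH2Cl2, −78 °C; i-Pr2NEt, −78 to −30 °C; cold pH 7 quench; used at once
Reagents that add atoms: none
Why: Swern oxidation acting directly on a primary triethylsilyl ether (the chlorosulfonium ion attacks the silyl ether oxygen) gives the C8 aldehyde in one step; the cold hindered-amine quench limits isomerisation of the β,γ-unsaturated aldehyde and epimerisation at C6.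

Step 12
Reactants: 19 (3E)-5-[(4S,5Z)-5-{[(2R)-4-(methoxymethyl)-5-oxo-2,5-dihydrofuran-2-yl]methylidene}-2,2-dimethyl-1,3-dioxan-4-yl]-3-methylpent-3-enal
Product: 20 (3S,6R,7R,8R)-8-hydroxy-3,15-O-isopropylidenegermacra-1(10)E,4Z,11(13)-trien-12,6-olide
Conditions: SmI2 (3 equiv), THF, syringe-pump addition of 19 to 2 mM, −78 °C to rt, no HMPA; sat. NH4Cl
Reagents that add atoms: none
Why: Proposed new method: single-electron reduction of the aldehyde gives a samarium ketyl radical that adds 10-exo-trig to the β-carbon C7 of the butenolide on the face anti to the C5 substituent at C6 (trans lactone, as in radical additions to 5-substituted furan-2(5H)-ones), through the anti transition state (O–Sm anti to C11, H8 inside, C9 antiperiplanar to C6) that gives 8R, after which the α-lactone radical is reduced to the trivalent samarium enolate and expels methoxide (E1cB) to form the α-methylene lactone; the closest known reaction types are SmI2 ketyl–enoate couplings and medium-ring ketyl–olefin cyclizations combined with radical addition–β-elimination on 2-(alkoxymethyl)acrylates.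

Step 13
Reactants: 20 (3S,6R,7R,8R)-8-hydroxy-3,15-O-isopropylidenegermacra-1(10)E,4Z,11(13)-trien-12,6-olide; 21 (S)-2-methylbutanoic acid
Product: 22 (3S,6R,7R,8R)-3,15-O-isopropylidene-8-[(2S)-2-methylbutanoyloxy]germacra-1(10)E,4Z,11(13)-trien-12,6-olide
Conditions: 21, DCC, DMAP (10 mol%), CH2Cl2, 0 °C to rt
Reagents that add atoms: none
Why: Steglich esterification of the only free hydroxyl proceeds with retention at C8, and the side-chain stereocentre comes from the enantiopure acid.

Step 14
Reactants: 22 (3S,6R,7R,8R)-3,15-O-isopropylidene-8-[(2S)-2-methylbutanoyloxy]germacra-1(10)E,4Z,11(13)-trien-12,6-olide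
Product: 23 (3S,6R,7R,8R)-3,15-dihydroxy-8-[(2S)-2-methylbutanoyloxy]germacra-1(10)E,4Z,11(13)-trien-12,6-olide
Conditions: AcOH/THF/H2O (3:1:1), rt
Reagents that add atoms: none
Why: Mild acid hydrolysis of the strained 5-alkylidene-1,3-dioxane acetonide, carried out before the acid-sensitive epoxide exists; ester, lactone and alkenes are untouched.

Step 15
Reactants: 23 (3S,6R,7R,8R)-3,15-dihydroxy-8-[(2S)-2-methylbutanoyloxy]germacra-1(10)E,4Z,11(13)-trien-12,6-olide
Product: 24 (1R,3S,6R,7R,8R,10R)-1,10-epoxy-3,15-dihydroxy-8-[(2S)-2-methylbutanoyloxy]germacra-4Z,11(13)-dien-12,6-olide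
Conditions: mCPBA (1.05 equiv), NaHCO3, CH2Cl2, 0 °C
Reagents that add atoms: 3-chloroperoxybenzoic acid, OOC(=O)c1cccc(Cl)c1
Why: Prilezhaev epoxidation is chemoselective for the electron-rich 1(10)-alkene (the 4,5-alkene carries three allylic oxygens and the methylene lactone is electron-poor), and peripheral attack on the exposed face of the E-alkene in the heliangolide conformation is expected to give the 1R,10R epoxide.

**Compound list**
1 | but-3-yn-1-ol | C#CCCO | starting material
2 | (but-3-yn-1-yloxy)triethylsilane | C#CCCO[Si](CC)(CC)CC | intermediate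
3 | oxirane | C1CO1 | starting material
4 | dimethyl[(E)-2-methyl-4-(triethylsilyloxy)but-1-en-1-yl]alane (not isolated) | C[Al](C)/C=C(\C)CCO[Si](CC)(CC)CC | intermediate
5 | lithium butyl(dimethyl)[(E)-2-methyl-4-(triethylsilyloxy)but-1-en-1-yl]alanuide (not isolated) | [Li+].CCCC[Al-](C)(C)/C=C(\C)CCO[Si](CC)(CC)CC | intermediate
6 | (E)-4-methyl-6-(triethylsilyloxy)hex-3-en-1-ol | OCC/C=C(\C)CCO[Si](CC)(CC)CC | intermediate
7 | (E)-4-methyl-6-(triethylsilyloxy)hex-3-enal | O=CC/C=C(\C)CCO[Si](CC)(CC)CC | intermediate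
8 | but-2-yne-1,4-diol | OCC#CCO | starting material
9 | 4-hydroxybut-2-ynal | O=CC#CCO | intermediate
10 | (Z)-4-hydroxy-3-iodobut-2-enal | O=C/C=C(\I)CO | intermediate
11 | 3-methoxyprop-1-yne (methyl propargyl ether) | COCC#C | starting material
12 | (3-methoxyprop-1-yn-1-yl)(methyl)zinc (not isolated) | C[Zn]C#CCOC | intermediate
13 | (2Z,4R)-2-iodo-7-methoxyhept-2-en-5-yne-1,4-diol | COCC#C[C@H](O)/C=C(\I)CO | intermediate
14 | (4R,5Z,7S,9E)-6-(hydroxymethyl)-1-methoxy-10-methyl-12-(triethylsilyloxy)dodeca-5,9-dien-2-yne-4,7-diol | COCC#C[C@H](O)/C=C(/CO)[C@@H](O)C/C=C(\C)CCO[Si](CC)(CC)CC | intermediate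
15 | cyclic sodium alkenylalanate from 14: Al on C2 and on O4, two 2-methoxyethoxy groups on Al, other hydroxyls drawn free (not isolated) | [Na+].COCC1=C[C@@H](/C=C(/CO)[C@@H](O)C/C=C(\C)CCO[Si](CC)(CC)CC)O[Al-]1(OCCOC)OCCOC | intermediate
16 | (2Z,4R,5Z,7S,9E)-6-(hydroxymethyl)-2-iodo-1-methoxy-10-methyl-12-(triethylsilyloxy)dodeca-2,5,9-triene-4,7-diol | COC/C(I)=C/[C@H](O)/C=C(/CO)[C@@H](O)C/C=C(\C)CCO[Si](CC)(CC)CC | intermediate
17 | (5R)-5-[(1Z,3S,5E)-3-hydroxy-2-(hydroxymethyl)-6-methyl-8-(triethylsilyloxy)octa-1,5-dien-1-yl]-3-(methoxymethyl)furan-2(5H)-one | COCC1=C[C@@H](/C=C(/CO)[C@@H](O)C/C=C(\C)CCO[Si](CC)(CC)CC)OC1=O | intermediate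
18 | (5R)-5-{(Z)-[(4S)-2,2-dimethyl-4-[(2E)-3-methyl-5-(triethylsilyloxy)pent-2-en-1-yl]-1,3-dioxan-5-ylidene]methyl}-3-(methoxymethyl)furan-2(5H)-one | COCC1=C[C@@H](/C=C2/COC(C)(C)O[C@H]2C/C=C(\C)CCO[Si](CC)(CC)CC)OC1=O | intermediate
19 | (3E)-5-[(4S,5Z)-5-{[(2R)-4-(methoxymethyl)-5-oxo-2,5-dihydrofuran-2-yl]methylidene}-2,2-dimethyl-1,3-dioxan-4-yl]-3-methylpent-3-enal | COCC1=C[C@@H](/C=C2/COC(C)(C)O[C@H]2C/C=C(\C)CC=O)OC1=O | intermediate
20 | (3S,6R,7R,8R)-8-hydroxy-3,15-O-isopropylidenegermacra-1(10)E,4Z,11(13)-trien-12,6-olide (ten-membered carbocycle, trans-fused α-methylene γ-lactone at C6/C7, acetonide across O3/O15) | C=C1C(=O)O[C@@H]2/C=C3/COC(C)(C)O[C@H]3C/C=C(\C)C[C@@H](O)[C@@H]12 | intermediate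
21 | (S)-2-methylbutanoic acid | CC[C@H](C)C(=O)O | starting material
22 | (3S,6R,7R,8R)-3,15-O-isopropylidene-8-[(2S)-2-methylbutanoyloxy]germacra-1(10)E,4Z,11(13)-trien-12,6-olide | C=C1C(=O)O[C@@H]2/C=C3/COC(C)(C)O[C@H]3C/C=C(\C)C[C@@H](OC(=O)[C@@H](C)CC)[C@@H]12 | intermediate
23 | (3S,6R,7R,8R)-3,15-dihydroxy-8-[(2S)-2-methylbutanoyloxy]germacra-1(10)E,4Z,11(13)-trien-12,6-olide | C=C1C(=O)O[C@@H]2/C=C(/CO)[C@@H](O)C/C=C(\C)C[C@@H](OC(=O)[C@@H](C)CC)[C@@H]12 | intermediate
24 | (1R,3S,6R,7R,8R,10R)-1,10-epoxy-3,15-dihydroxy-8-[(2S)-2-methylbutanoyloxy]germacra-4Z,11(13)-dien-12,6-olide (CNP0267576.2) | C=C1C(=O)O[C@@H]2/C=C(/CO)[C@@H](O)C[C@H]3O[C@]3(C)C[C@@H](OC(=O)[C@@H](C)CC)[C@@H]12 | target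

**Step count and risks**
Total step count: 15. Longest linear sequence: 12 steps (steps 1–3 then 7–15, or steps 4–6 then 7–15).

Most likely to fail, step 12 (radical macrocyclization). The ten-membered closure competes with reduction of the butenolide and with pinacol coupling, and the C8 configuration rests on the anti transition-state argument; chelation of the ketyl oxygen by the methoxymethyl group would give the other C8 epimer. The fallback covers the stereochemical outcome only. It sets out from 19: if the same SmI2 closure delivers mainly the C8-epimeric alcohol F1, the carbodiimide coupling of step 13 is replaced by a Mitsunobu esterification of F1 with acid 21 (PPh3, DIAD, toluene, 0 °C). This installs the ester with SN2 inversion at C8 and comes back to the route at 22.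

Second, step 7 (ligand-controlled C3 carbinol). The chiral sulfonamide may give poor selectivity with a substrate that carries two free hydroxyls. The fallback sets out from 13 and replaces the chromium coupling by an amino-alcohol-catalysed organozinc addition. Both hydroxyls are silylated (TMSCl, Et3N, CH2Cl2) to the bis(trimethylsilyl) ether F2. Iodine–lithium exchange (t-BuLi, Et2O, −78 °C) and ZnBr2 give the alkenylzinc bromide F3, which adds to aldehyde 7 in the presence of (+)-MIB (10 mol%) to give the silylated adduct F4. K2CO3 in MeOH at 0 °C removes the two trimethylsilyl ethers while the triethylsilyl ether stays, and the route is rejoined at 14.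

Third, step 15 (face of epoxidation). If the peracid attacks the other face of the 1(10)-alkene, the fallback sets out from 23 and builds the epoxide in two steps with the opposite facial sense. NBS in THF/H2O at 0 °C forms the bromonium ion on the face the peracid prefers, and water opens it at the tertiary C10 from the other face to give the bromohydrin F5. K2CO3 in acetone then closes the oxirane by displacement of bromide with inversion at C1, and the route is rejoined at 24.

Further compounds
F1 | step 12 | (3S,6R,7R,8S)-8-hydroxy-3,15-O-isopropylidenegermacra-1(10)E,4Z,11(13)-trien-12,6-olide (C8 epimer of 20) | C=C1C(=O)O[C@@H]2/C=C3/COC(C)(C)O[C@H]3C/C=C(\C)C[C@H](O)[C@@H]12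
F2 | step 7 | (2Z,4R)-2-iodo-7-methoxy-1,4-bis(trimethylsilyloxy)hept-2-en-5-yne | COCC#C[C@H](O[Si](C)(C)C)/C=C(\I)CO[Si](C)(C)C
F3 | step 7 | bromo[(2Z,4R)-7-methoxy-1,4-bis(trimethylsilyloxy)hept-2-en-5-yn-2-yl]zinc | COCC#C[C@H](O[Si](C)(C)C)/C=C(\[Zn]Br)CO[Si](C)(C)C
F4 | step 7 | (4R,5Z,7S,9E)-1-methoxy-10-methyl-12-(triethylsilyloxy)-4-(trimethylsilyloxy)-6-[(trimethylsilyloxy)methyl]dodeca-5,9-dien-2-yn-7-ol | COCC#C[C@H](O[Si](C)(C)C)/C=C(/CO[Si](C)(C)C)[C@@H](O)C/C=C(\C)CCO[Si](CC)(CC)CC
F5 | step 15 | (1S,3S,6R,7R,8R,10R)-1-bromo-3,10,15-trihydroxy-8-[(2S)-2-methylbutanoyloxy]germacra-4Z,11(13)-dien-12,6-olide | C=C1C(=O)O[C@@H]2/C=C(/CO)[C@@H](O)C[C@H](Br)[C@@](O)(C)C[C@@H](OC(=O)[C@@H](C)CC)[C@@H]12
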